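**Retrosynthetic overview**

1. Target 4-bromo-3-butyl-5-(dibromomethylene)furan-2(5H)-one ⇒ the 5-ylidenetetronic acid 3-butyl-5-(dibromomethylene)-4-hydroxyfuran-2(5H)-one (C4–Br from C4–OH by bromodehydroxylation).
2. Tetronic acid ⇒ opened at C3–C4 (Dieckmann-type ring closure) and, in the same flask, at O1–C2 (O-acylation): hexanoyl chloride + ethyl 3,3-dibromopyruvate. The furanone, the only ring, is made in this one operation with the C3 butyl group, the C5=CBr2 unit and an oxygen handle at C4 in place.
3. Enabling feature: in the ring O1–C2(=O)–C3–C4–C5, C3 is the α-carbon of a hexanoyl unit (latent ester enolate) and the bromine-bearing C4 stands 1,3 to the lactone carbonyl C2. C4 can therefore enter one oxidation level higher as an ester carbonyl (masked β-keto ester = tetronic acid). O1 on C5 is the enol oxygen of a dibromopyruvate and holds C3 and C4 in a 1,5-relationship.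
4. Ethyl 3,3-dibromopyruvate ⇒ ethyl pyruvate + 2 Br2.

Key step: step 2

Remark: the target has no stereocentre and its exocyclic alkene carries two identical bromine atoms, so it is a single achiral stereoisomer and no enantio- or E/Z-control is required.

**Step 1**
Reactants: 1 ethyl pyruvate (ethyl 2-oxopropanoate)
Product: 3 ethyl 3,3-dibromo-2-oxopropanoate, via ethyl 3-bromo-2-oxopropanoate 2 (not isolated)
Conditions: Br2 (2.1 equiv), cat. H2SO4, CHCl3, 0 → 60 °C; distillation
Reagents that add atoms: bromine, BrBr
Why: Acid-catalysed α-bromination of a ketone through its enol, in which the methyl group is the only enolisable position and each bromine slows the next enolisation, so two equivalents should stop at the gem-dibromide (no stereocentre is formed).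

**Step 2**
Reactants: 3 ethyl 3,3-dibromo-2-oxopropanoate; 4 hexanoyl chloride
Product: 8 3-butyl-5-(dibromomethylene)-4-hydroxyfuran-2(5H)-one, via lithium enolate 5 (not isolated), via enol ester 6 (not isolated), via lithium tetronate 7 (not isolated)
Conditions: LiHMDS (1.05 equiv), THF, −78 °C; 4 (1.0 equiv), −78 → −20 °C; recool, LiHMDS (2.1 equiv), −78 → 0 °C; then 1 M HCl
Reagents that add atoms: none
Why: LiHMDS removes the doubly activated CHBr2 proton of 3 to give lithium enolate 5, which hexanoyl chloride acylates on oxygen (carbon attack would have to build a quaternary CBr2 centre) to give enol ester 6; two further equivalents of base enolise the hexanoyl CH2, the only acidic C–H left, and this ester enolate (C3) adds to the adjacent ethyl ester carbonyl (C4) and expels ethoxide, the product being deprotonated at once to the vinylogous carboxylate 7, which makes the Claisen step irreversible until the acid quench releases 8. The closest known reaction type is the Dieckmann (Lacey–Dieckmann) condensation of α-(acyloxy)acrylates, that is of enol esters of α-keto esters, to 5-ylidenetetronic acids, telescoped here with the enol ester formation in the manner of tandem transesterification–Dieckmann tetronic acid syntheses. The furanone, the only ring, closes by 5-exo-trig attack of the enolate carbon on the exocyclic ester C=O, forming the C3–C4 bond with O1 as the tether. No stereocentre is created and the C5=CBr2 alkene has two identical bromines, so no stereocontrol is needed. The step needs O- over C-acylation, acyl attack over conjugate addition–elimination at the CBr2 carbon, and ring closure faster than loss of butylketene from the enolate of 6; the steric shielding of the dibrominated carbon, the 5-endo-trig geometry the conjugate pathway would require, and the enforced 1,5-proximity of C3 and C4 at −78 °C with a non-nucleophilic amide base should secure these.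

**Step 3**
Reactants: 8 3-butyl-5-(dibromomethylene)-4-hydroxyfuran-2(5H)-one
Product: 10 4-bromo-3-butyl-5-(dibromomethylene)furan-2(5H)-one, via O-iminium salt 9 (not isolated)
Conditions: (COBr)2 (1.3 equiv), DMF (1.5 equiv), CH2Cl2, 0 °C → rt
Reagents that add atoms: oxalyl bromide, O=C(Br)C(Br)=O
Why: Bromodehydroxylation of a tetronic acid (a vinylogous carboxylic acid) with the bromo-Vilsmeier reagent, by O-formiminium activation of the C4 enol and addition–elimination of bromide at C4, the standard conversion of tetronic acids into 4-bromofuran-2(5H)-ones; the dibromoalkene and the lactone should be inert to these acidic, non-reducing conditions.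

**Compound list**

1 | ethyl pyruvate (ethyl 2-oxopropanoate) | CCOC(=O)C(C)=O | starting material
2 | ethyl 3-bromo-2-oxopropanoate | CCOC(=O)C(=O)CBr | intermediate (not isolated)
3 | ethyl 3,3-dibromo-2-oxopropanoate | CCOC(=O)C(=O)C(Br)Br | intermediate
4 | hexanoyl chloride | CCCCCC(Cl)=O | starting material
5 | lithium 2,2-dibromo-1-(ethoxycarbonyl)ethen-1-olate | [Li+].CCOC(=O)C([O-])=C(Br)Br | intermediate (not isolated)
6 | ethyl 3,3-dibromo-2-(hexanoyloxy)prop-2-enoate | CCCCCC(=O)OC(=C(Br)Br)C(=O)OCC | intermediate (not isolated)
7 | lithium 4-butyl-2-(dibromomethylene)-5-oxo-2,5-dihydrofuran-3-olate | [Li+].CCCCC1=C([O-])C(=C(Br)Br)OC1=O | intermediate (not isolated)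
8 | 3-butyl-5-(dibromomethylene)-4-hydroxyfuran-2(5H)-one | CCCCC1=C(O)C(=C(Br)Br)OC1=O | intermediate
9 | N-({[4-butyl-2-(dibromomethylene)-5-oxo-2,5-dihydrofuran-3-yl]oxy}methylidene)-N-methylmethanaminium bromide | CCCCC1=C(OC=[N+](C)C)C(=C(Br)Br)OC1=O.[Br-] | intermediate (not isolated)
10 | 4-bromo-3-butyl-5-(dibromomethylene)furan-2(5H)-one | CCCCC1=C(Br)C(=C(Br)Br)OC1=O | target

**Step count**

Total steps: 3. Longest linear sequence: 3 steps (1 → 3 → 8 → 10; hexanoyl chloride 4 enters in step 2).

**Steps most likely to fail**

1. Step 2. The ester enolate of the enol ester may fragment into butylketene and the dibromopyruvate enolate, or the enol ester may be cleaved by the base, before the ring closes; C-acylation in the first stage would also divert material. The fallback avoids an enol ester enolate altogether; it sets out from 4 and comes back to the route at 10. Hexanoyl chloride 4 would be converted with lithium trimethylsilanolate into trimethylsilyl hexanoate F1, and LDA/Me3SiCl would turn this into the ketene acetal 1,1-bis(trimethylsilyloxy)hex-1-ene F2. The Me3SiOTf-catalysed cyclisation of this bis(silyl) ketene acetal with oxalyl chloride should give 3-butyl-4-hydroxyfuran-2,5-dione F3, and oxalyl bromide/DMF should convert it into 3-bromo-4-butylfuran-2,5-dione F4. A Ramirez dibromo-olefination (CBr4, PPh3) should then occur at the more electrophilic anhydride carbonyl, the one next to the C–Br carbon, which is inductively activated and not vinylogously deactivated by the bromine lone pair, and deliver 10 directly.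

2. Step 1. The bromination may not stop cleanly at the dibromo stage, giving mono-, di- and tribromides that are hard to separate, and the product may hydrate. The fallback fixes the bromine count by stoichiometric addition–elimination cycles; it sets out from 1 and comes back to the route at 6. Ethyl pyruvate 1 would be O-acylated with 4 (Et3N, cat. DMAP, CH2Cl2) to ethyl 2-(hexanoyloxy)prop-2-enoate F5. Addition of bromine would give ethyl 2,3-dibromo-2-(hexanoyloxy)propanoate F6, and Et3N-induced loss of HBr would give ethyl 3-bromo-2-(hexanoyloxy)prop-2-enoate F7, whose alkene geometry is irrelevant. A second bromine addition, to ethyl 2,3,3-tribromo-2-(hexanoyloxy)propanoate F8, and a second elimination would give enol ester 6, which would then be isolated and cyclised to 8 with LiHMDS (2.1 equiv) as in the second stage of step 2.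

3. Step 3. Substitution at the hindered, cross-conjugated C4 may stall at the activated-enol stage, or the enol lactone may degrade under the HBr that is released. The fallback separates activation from substitution; it sets out from 8 and comes back to the route at 10. Tetronic acid 8 would be converted (Tf2O, 2,6-lutidine, CH2Cl2, −78 °C) into 4-butyl-2-(dibromomethylene)-5-oxo-2,5-dihydrofuran-3-yl trifluoromethanesulfonate F9, and this isolated vinylogous acyl triflate would be treated with LiBr in acetone, bromide adding at C4 and expelling triflate (addition–elimination) to give 10 under neutral conditions.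

**Further compounds**

F1 | step 2 | trimethylsilyl hexanoate | CCCCCC(=O)O[Si](C)(C)C
F2 | step 2 | 1,1-bis(trimethylsilyloxy)hex-1-ene | CCCCC=C(O[Si](C)(C)C)O[Si](C)(C)C
F3 | step 2 | 3-butyl-4-hydroxyfuran-2,5-dione | CCCCC1=C(O)C(=O)OC1=O
F4 | step 2 | 3-bromo-4-butylfuran-2,5-dione | CCCCC1=C(Br)C(=O)OC1=O
F5 | step 1 | ethyl 2-(hexanoyloxy)prop-2-enoate | CCCCCC(=O)OC(=C)C(=O)OCC
F6 | step 1 | ethyl 2,3-dibromo-2-(hexanoyloxy)propanoate (racemic) | CCCCCC(=O)OC(Br)(CBr)C(=O)OCC
F7 | step 1 | ethyl 3-bromo-2-(hexanoyloxy)prop-2-enoate (E/Z mixture) | CCCCCC(=O)OC(=CBr)C(=O)OCC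
F8 | step 1 | ethyl 2,3,3-tribromo-2-(hexanoyloxy)propanoate (racemic) | CCCCCC(=O)OC(Br)(C(Br)Br)C(=O)OCC
F9 | step 3 | 4-butyl-2-(dibromomethylene)-5-oxo-2,5-dihydrofuran-3-yl trifluoromethanesulfonate | CCCCC1=C(OS(=O)(=O)C(F)(F)F)C(=C(Br)Br)OC1=O
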